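**Retrosynthetic overview**
- Thiocladospolide F is a C2-symmetric thioether, so both C–S bonds are cut: two molecules of one silyl-protected 12-membered (E)-4-oxo-2-enoate macrolide plus sulfide (double sulfa-Michael addition, last step).
- Macrolide ⇒ open-chain (E)-11-hydroxy-4-oxo-2-enoic acid (macrolactonisation); the acid ⇒ a 2-substituted furan (oxidative ring opening).
- Furyl alcohol ⇒ sp3–sp3 coupling of a five-carbon Grignard piece (C8–C12, from (R)-propylene oxide) with a furyl iodide (C1–C7, from furan; CBS reduction sets C5).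
- Ring order: each 12-membered lactone is closed first (step 11); the two finished rings are then joined through sulfur (step 12); no other ring is formed.

Numbering used in the explanations: C1–C12 are the carbons of the dodecanoic acid chain of each half (C1 ester carbon, C2 sulfur-bearing carbon, C4 ketone, C5 hydroxy carbon, C11 methyl carbinol).
Assumption: sulfur adds to C2 of the ring enone from the exposed peripheral face (the C2 Si face), which gives the 2S configuration of the target; this facial preference is not proven here and the first fallback covers the other outcome.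

Step 1
Reactants: 1 (R)-2-methyloxirane; 2 vinylmagnesium bromide
Product: 3 (R)-pent-4-en-2-ol
Conditions: CuI (10 mol %), THF, −30 to 0 °C
Reagents that add atoms: none
Why: Copper-catalysed Grignard opening of the epoxide (SN2 at the CH2 carbon) leaves the existing stereocentre untouched, so the R centre of 1 is carried through to become C11.

Step 2
Reactants: 3 (R)-pent-4-en-2-ol
Product: 4 (R)-triethyl(pent-4-en-2-yloxy)silane
Conditions: TESCl, imidazole, CH2Cl2, 0 °C to rt
Reagents that add atoms: chlorotriethylsilane, CC[Si](Cl)(CC)CC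
Why: Silyl ether formation protects the secondary alcohol with a triethylsilyl group that survives the next steps but can later be removed by mild acid in the presence of a TBS ether.

Step 3
Reactants: 4 (R)-triethyl(pent-4-en-2-yloxy)silane
Product: 6 (R)-4-(triethylsilyloxy)pentan-1-ol, via alkylborane 5 (not isolated)
Conditions: 9-BBN (1.2 equiv), THF, 0 °C to rt; then aqueous NaOH, H2O2, 0 °C
Reagents that add atoms: hydrogen peroxide, OO
Why: Brown hydroboration–oxidation with the bulky 9-BBN places boron and then oxygen on the terminal carbon (anti-Markovnikov) without touching the stereocentre.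

Step 4
Reactants: 6 (R)-4-(triethylsilyloxy)pentan-1-ol
Product: 7 (R)-(5-bromopentan-2-yloxy)triethylsilane
Conditions: CBr4, PPh3, 2,6-lutidine, CH2Cl2, 0 °C
Reagents that add atoms: carbon tetrabromide, BrC(Br)(Br)Br
Why: The Appel reaction converts the primary alcohol into the bromide by SN2 displacement of an oxyphosphonium group under buffered conditions that keep the acid-labile silyl ether.

Step 5
Reactants: 8 furan; 9 3-chloropropanoyl chloride
Product: 10 3-chloro-1-(furan-2-yl)propan-1-one
Conditions: SnCl4 (1.1 equiv), CH2Cl2, −40 to 0 °C, furan added last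
Reagents that add atoms: none
Why: Friedel–Crafts acylation takes place at C2 of furan, its most nucleophilic position, and a mild Lewis acid at low temperature limits polymerisation of the furan.

Step 6
Reactants: 10 3-chloro-1-(furan-2-yl)propan-1-one
Product: 11 (S)-3-chloro-1-(furan-2-yl)propan-1-ol
Conditions: (R)-2-methyl-CBS-oxazaborolidine (10 mol %), BH3·SMe2 (0.6 equiv), THF, −20 °C; then MeOH
Reagents that add atoms: none
Why: Corey–Bakshi–Shibata reduction with the (R)-oxazaborolidine treats the furyl group as the large substituent, as with aryl ketones, and so gives the S alcohol that becomes C5, under neutral conditions that avoid loss of HCl from the β-chloro ketone; any minor enantiomer becomes a separable diastereomer after step 9.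

Step 7
Reactants: 11 (S)-3-chloro-1-(furan-2-yl)propan-1-ol
Product: 12 (S)-tert-butyl[3-chloro-1-(furan-2-yl)propoxy]dimethylsilane
Conditions: TBSCl, imidazole, DMF, rt
Reagents that add atoms: tert-butyldimethylsilyl chloride, CC(C)(C)[Si](C)(C)Cl
Why: Silylation protects the furyl carbinol as a robust TBS ether, which is needed later to block an Achmatowicz rearrangement when the furan is oxidised.

Step 8
Reactants: 12 (S)-tert-butyl[3-chloro-1-(furan-2-yl)propoxy]dimethylsilane
Product: 13 (S)-tert-butyl[1-(furan-2-yl)-3-iodopropoxy]dimethylsilane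
Conditions: NaI (3 equiv), NaHCO3 (0.1 equiv), butan-2-one, 80 °C
Reagents that add atoms: sodium iodide, [Na+].[I-]
Why: The Finkelstein reaction (SN2 at the primary carbon, driven by precipitation of NaCl) gives the iodide needed for the copper-catalysed coupling and does not touch the stereocentre.

Step 9
Reactants: 7 (R)-(5-bromopentan-2-yloxy)triethylsilane; 13 (S)-tert-butyl[1-(furan-2-yl)-3-iodopropoxy]dimethylsilane
Product: 16 (2R,8S)-8-(tert-butyldimethylsilyloxy)-8-(furan-2-yl)octan-2-ol, via Grignard reagent 14 (not isolated), via bis-silyl ether 15 (not isolated)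
Conditions: 7 (1.5 equiv), Mg, THF, 40 °C; then 13, Li2CuCl4 (5 mol %), THF, −20 to 0 °C; then crude product, PPTS, MeOH, 0 °C to rt
Reagents that add atoms: none
Why: Kochi-type copper-catalysed sp3–sp3 cross-coupling of the alkyl Grignard reagent with the primary iodide forms the C7–C8 bond without touching either stereocentre, and mild acid methanolysis then removes only the more labile triethylsilyl ether.

Step 10
Reactants: 16 (2R,8S)-8-(tert-butyldimethylsilyloxy)-8-(furan-2-yl)octan-2-ol
Product: 19 (2E,5S,11R)-5-(tert-butyldimethylsilyloxy)-11-hydroxy-4-oxododec-2-enoic acid, via Z enal 17 (not isolated), via E enal 18 (not isolated)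
Conditions: NBS (1.05 equiv), NaHCO3, acetone/H2O (10:1), −15 °C; pyridine, rt; then NaClO2, NaH2PO4, 2-methyl-2-butene, t-BuOH/H2O, 0 °C to rt
Reagents that add atoms: water, O; sodium chlorite, [Na+].[O-]Cl=O
Why: Oxidative ring opening of the 2-substituted furan by NBS in water gives the cis ene-dicarbonyl compound, pyridine isomerises it to the trans enal and Pinnick oxidation gives the acid, while the silyl ether blocks the Achmatowicz pathway and C5 is not involved.

Step 11
Reactants: 19 (2E,5S,11R)-5-(tert-butyldimethylsilyloxy)-11-hydroxy-4-oxododec-2-enoic acid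
Product: 21 (3E,6S,12R)-6-(tert-butyldimethylsilyloxy)-12-methyl-1-oxacyclododec-3-ene-2,5-dione, via mixed anhydride 20 (not isolated)
Conditions: MNBA (1.3 equiv), DMAP (0.2 equiv), Et3N (3 equiv), CH2Cl2 (1 mM, 19 added over 12 h), rt
Reagents that add atoms: none
Why: Shiina macrolactonisation activates the carboxyl group as a mixed anhydride and DMAP transfers the acyl group to the C11 hydroxyl at room temperature and high dilution, so the 12-membered ring closes with retention at C11 and with little risk of epimerising the α-silyloxy ketone.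

Step 12
Reactants: 21 (3E,6S,12R)-6-(tert-butyldimethylsilyloxy)-12-methyl-1-oxacyclododec-3-ene-2,5-dione (two molecules)
Product: 24 thiocladospolide F, via thiol 22 (not isolated), via bis-silyl sulfide 23 (not isolated)
Conditions: Na2S·9H2O (0.5 equiv), NaH2PO4/Na2HPO4 buffer (pH 7.5), MeCN, degassed, 0 °C to rt; then 48% aqueous HF, MeCN, 0 °C to rt
Reagents that add atoms: sodium sulfide, [Na+].[Na+].[S-2]
Why: In this double sulfa-Michael addition hydrosulfide attacks C2 (β to the ketone) from the exposed peripheral face of the ring to give thiol 22, which adds in the same sense to a second molecule of 21 so that both new C–S centres are S, and HF then cleaves both silyl ethers, unveiling the base-sensitive α-hydroxy ketones only under acid.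

**Compound list**
1 | (R)-2-methyloxirane ((R)-propylene oxide) | C[C@@H]1CO1 | starting material
2 | vinylmagnesium bromide | C=C[Mg]Br | starting material
3 | (R)-pent-4-en-2-ol | C[C@@H](O)CC=C | intermediate
4 | (R)-triethyl(pent-4-en-2-yloxy)silane | C[C@@H](O[Si](CC)(CC)CC)CC=C | intermediate
5 | (R)-9-[4-(triethylsilyloxy)pentyl]-9-borabicyclo[3.3.1]nonane | C[C@@H](O[Si](CC)(CC)CC)CCCB1C2CCCC1CCC2 | intermediate
6 | (R)-4-(triethylsilyloxy)pentan-1-ol | C[C@@H](O[Si](CC)(CC)CC)CCCO | intermediate
7 | (R)-(5-bromopentan-2-yloxy)triethylsilane | C[C@@H](O[Si](CC)(CC)CC)CCCBr | intermediate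
8 | furan | c1ccoc1 | starting material
9 | 3-chloropropanoyl chloride | O=C(Cl)CCCl | starting material
10 | 3-chloro-1-(furan-2-yl)propan-1-one | O=C(CCCl)c1ccco1 | intermediate
11 | (S)-3-chloro-1-(furan-2-yl)propan-1-ol | O[C@@H](CCCl)c1ccco1 | intermediate
12 | (S)-tert-butyl[3-chloro-1-(furan-2-yl)propoxy]dimethylsilane | CC(C)(C)[Si](C)(C)O[C@@H](CCCl)c1ccco1 | intermediate
13 | (S)-tert-butyl[1-(furan-2-yl)-3-iodopropoxy]dimethylsilane | CC(C)(C)[Si](C)(C)O[C@@H](CCI)c1ccco1 | intermediate
14 | (R)-[4-(triethylsilyloxy)pentyl]magnesium bromide | C[C@@H](O[Si](CC)(CC)CC)CCC[Mg]Br | intermediate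
15 | tert-butyl{[(1S,7R)-1-(furan-2-yl)-7-(triethylsilyloxy)octyl]oxy}dimethylsilane | C[C@@H](O[Si](CC)(CC)CC)CCCCC[C@H](O[Si](C)(C)C(C)(C)C)c1ccco1 | intermediate
16 | (2R,8S)-8-(tert-butyldimethylsilyloxy)-8-(furan-2-yl)octan-2-ol | C[C@@H](O)CCCCC[C@H](O[Si](C)(C)C(C)(C)C)c1ccco1 | intermediate
17 | (2Z,5S,11R)-5-(tert-butyldimethylsilyloxy)-11-hydroxy-4-oxododec-2-enal | C[C@@H](O)CCCCC[C@H](O[Si](C)(C)C(C)(C)C)C(=O)/C=C\C=O | intermediate
18 | (2E,5S,11R)-5-(tert-butyldimethylsilyloxy)-11-hydroxy-4-oxododec-2-enal | C[C@@H](O)CCCCC[C@H](O[Si](C)(C)C(C)(C)C)C(=O)/C=C/C=O | intermediate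
19 | (2E,5S,11R)-5-(tert-butyldimethylsilyloxy)-11-hydroxy-4-oxododec-2-enoic acid | C[C@@H](O)CCCCC[C@H](O[Si](C)(C)C(C)(C)C)C(=O)/C=C/C(=O)O | intermediate
20 | mixed anhydride of 19 with 2-methyl-6-nitrobenzoic acid | C[C@@H](O)CCCCC[C@H](O[Si](C)(C)C(C)(C)C)C(=O)/C=C/C(=O)OC(=O)c1c(C)cccc1[N+](=O)[O-] | intermediate
21 | (3E,6S,12R)-6-(tert-butyldimethylsilyloxy)-12-methyl-1-oxacyclododec-3-ene-2,5-dione | C[C@@H]1CCCCC[C@H](O[Si](C)(C)C(C)(C)C)C(=O)/C=C/C(=O)O1 | intermediate
22 | (3S,6S,12R)-6-(tert-butyldimethylsilyloxy)-12-methyl-3-sulfanyl-1-oxacyclododecane-2,5-dione | C[C@@H]1CCCCC[C@H](O[Si](C)(C)C(C)(C)C)C(=O)C[C@H](S)C(=O)O1 | intermediate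
23 | (3S,3'S,6S,6'S,12R,12'R)-3,3'-sulfanediylbis[6-(tert-butyldimethylsilyloxy)-12-methyl-1-oxacyclododecane-2,5-dione] | C[C@@H]1CCCCC[C@H](O[Si](C)(C)C(C)(C)C)C(=O)C[C@H](S[C@H]2CC(=O)[C@@H](O[Si](C)(C)C(C)(C)C)CCCCC[C@@H](C)OC2=O)C(=O)O1 | intermediate
24 | thiocladospolide F, (3S,3'S,6S,6'S,12R,12'R)-3,3'-sulfanediylbis(6-hydroxy-12-methyl-1-oxacyclododecane-2,5-dione) | C[C@@H]1CCCCC[C@H](O)C(=O)C[C@H](S[C@H]2CC(=O)[C@@H](O)CCCCC[C@@H](C)OC2=O)C(=O)O1 | target

**Totals**
Total step count: 12.
Longest linear sequence: 8 steps (steps 1–4 or steps 5–8, followed by steps 9–12).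

**Steps most likely to fail, with fallbacks**

The double sulfa-Michael addition of step 12 is the least certain step. Both new C2 centres depend on the facial bias of the macrocyclic enone, and the second addition may stall at thiol 22. The fallback sets out from 21 and makes the two C–S bonds one at a time under reagent control. Thioacetic acid is added to 21 under a quinine- or quinidine-derived bifunctional squaramide catalyst (toluene, −20 °C), using the pseudo-enantiomer that favours the (3S) product. This gives the S-acetyl adduct S-[(3S,6S,12R)-6-(tert-butyldimethylsilyloxy)-12-methyl-2,5-dioxo-1-oxacyclododecan-3-yl] ethanethioate F1, whose C3 epimers can be separated and assigned before the second bond is formed. Methanolysis of F1 (K2CO3, degassed MeOH, −20 °C) in the presence of one further equivalent of 21 releases the thiol, so the fallback comes back to the route at 22. The thiol is trapped as 23 and desilylated with HF as in step 12.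

The macrolactonisation of step 11 is the second risk. The activated ene-dione acid can add DMAP, scramble its double-bond geometry, epimerise at C5 or oligomerise. The fallback sets out from 19 and masks the enone during ring closure. Thiophenol (catalytic Et3N, CH2Cl2, 0 °C) adds to 19 to give (5S,11R)-5-(tert-butyldimethylsilyloxy)-11-hydroxy-4-oxo-2-(phenylsulfanyl)dodecanoic acid F2 as a mixture of C2 epimers, which does not matter. This plain keto acid is lactonised under the Shiina conditions to (6S,12R)-6-(tert-butyldimethylsilyloxy)-12-methyl-3-(phenylsulfanyl)-1-oxacyclododecane-2,5-dione F3. Oxidation with mCPBA (1 equiv, CH2Cl2, −78 °C) gives (6S,12R)-6-(tert-butyldimethylsilyloxy)-12-methyl-3-(phenylsulfinyl)-1-oxacyclododecane-2,5-dione F4. Warming F4 in toluene brings about sulfoxide syn-elimination towards the acidic C3 hydrogen, and the fallback comes back to the route at 21.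

The Friedel–Crafts acylation of step 5 is the third risk, because furan polymerises under Lewis acids and the β-chloro ketone can lose HCl. The fallback sets out from 9 (with 8) and reverses the polarity of the acylation. Acid chloride 9 and N,O-dimethylhydroxylamine hydrochloride (pyridine, CH2Cl2, 0 °C) give the Weinreb amide 3-chloro-N-methoxy-N-methylpropanamide F5. Furan 8 is lithiated (n-BuLi, THF, 0 °C) to furan-2-yllithium F6, which is added to F5 at −78 °C. Collapse of the chelated adduct on acidic work-up gives the ketone, so the fallback comes back to the route at 10.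

Further compounds
F1 | step 12 | S-[(3S,6S,12R)-6-(tert-butyldimethylsilyloxy)-12-methyl-2,5-dioxo-1-oxacyclododecan-3-yl] ethanethioate | C[C@@H]1CCCCC[C@H](O[Si](C)(C)C(C)(C)C)C(=O)C[C@H](SC(C)=O)C(=O)O1
F2 | step 11 | (5S,11R)-5-(tert-butyldimethylsilyloxy)-11-hydroxy-4-oxo-2-(phenylsulfanyl)dodecanoic acid (C2 epimers) | C[C@@H](O)CCCCC[C@H](O[Si](C)(C)C(C)(C)C)C(=O)CC(Sc1ccccc1)C(=O)O
F3 | step 11 | (6S,12R)-6-(tert-butyldimethylsilyloxy)-12-methyl-3-(phenylsulfanyl)-1-oxacyclododecane-2,5-dione (C3 epimers) | C[C@@H]1CCCCC[C@H](O[Si](C)(C)C(C)(C)C)C(=O)CC(Sc2ccccc2)C(=O)O1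
F4 | step 11 | (6S,12R)-6-(tert-butyldimethylsilyloxy)-12-methyl-3-(phenylsulfinyl)-1-oxacyclododecane-2,5-dione (epimers at C3 and sulfur) | C[C@@H]1CCCCC[C@H](O[Si](C)(C)C(C)(C)C)C(=O)CC(S(=O)c2ccccc2)C(=O)O1
F5 | step 5 | 3-chloro-N-methoxy-N-methylpropanamide | CON(C)C(=O)CCCl
F6 | step 5 | furan-2-yllithium | [Li]c1ccco1
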